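## Retrosynthetic overview

1. Target ⇒ lupulone. Ring B (the 2,2-dimethyl-2H-pyran) is opened at its O–C(CH3)2 bond. In the forward direction, one of the two enantiotopic C6 prenyl groups closes onto the C5 enol oxygen in a desymmetrising, dehydrogenative C–O ring closure. This single step makes ring B and the only stereocentre.
2. Lupulone ⇒ phlorisovalerophenone + three prenyl bromide (two aromatic C-prenylations, then one alkylative dearomatisation).
3. Phlorisovalerophenone ⇒ phloroglucinol + isovaleryl chloride (Friedel–Crafts acylation).
4. Ring order: ring A (the carbocycle) is bought as the arene and dearomatised in the second step. Ring B is closed last.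

Assumption: the sense of induction of a ligand in a new reaction cannot be predicted, so iPr-SPRIX stands for the enantiomer that gives the (R) product; the first run settles the choice.

Atom labels: lupulone numbering for 7 (C1 ring C=O next to C6, C2 acyl, C3 OH, C4 prenyl, C5 OH, C6 diprenyl); chromene numbering for 8 and 9.

## Route

Step 1
Reactants: 1 phloroglucinol; 2 isovaleryl chloride
Product: 3 phlorisovalerophenone
Conditions: AlCl3 (3.5 equiv), CH2Cl2/MeNO2, 0 to 40 °C; then ice/dilute aq HCl
Reagents that add atoms: isovaleryl chloride (2), CC(C)CC(=O)Cl
Why: Friedel–Crafts acylation of this very electron-rich arene stops after one acyl group because the aryl ketone is deactivated and held as its aluminium chelate, any O-acyl ester formed first is carried on to 3 by Fries rearrangement under the same conditions, and no stereocentre is formed.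

Step 2
Reactants: 3 phlorisovalerophenone; 4 prenyl bromide (3.1 equiv)
Product: 7 lupulone, via monoprenylphlorisovalerophenone 5 (not isolated), via deoxyhumulone 6 (not isolated)
Conditions: liquid NH3/Et2O, −78 to −33 °C, argon; evaporate NH3, dilute aq HCl; crystallise from hexane, store cold under argon
Reagents that add atoms: prenyl bromide (4), CC(C)=CCBr
Why: Threefold SN2 C-alkylation of the ambident ammonium phloroglucinolate by a soft allylic bromide in a strongly hydrogen-bonding medium favours carbon over oxygen, fills the two free ring carbons first (5, 6) and then hits an already prenylated carbon (alkylative dearomatisation), after which the delocalised lupulonate salt resists a fourth alkylation, and C6 carries two identical groups so no stereocentre arises.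

Step 3
Reactants: 7 lupulone
Product: 9 (4aR)-7-hydroxy-2,2-dimethyl-6-(3-methylbutanoyl)-4a,8-bis(3-methylbut-2-en-1-yl)-2H-chromen-5(4aH)-one (target), via alkylpalladium trifluoroacetate 8 (not isolated)
Conditions: Pd(OCOCF3)2 (10 mol %), the appropriate enantiomer of iPr-SPRIX (12 mol %), p-benzoquinone (1.1 equiv), 3 Å molecular sieves, CH2Cl2, argon, dark, 0 to 25 °C, stopped at about 85 % conversion
Reagents that add atoms: none
Why: Proposed new method: a desymmetrising, enantioselective 6-endo-trig Wacker-type dehydrogenative etherification in which the electrophilic, weakly donating SPRIX complex of divalent palladium binds one face of one of the two enantiotopic C6 prenyl alkenes, the only non-chelated enol oxygen (O5) attacks the dimethyl-substituted (Markovnikov) alkene carbon anti to palladium through a chair in which the planar dienone forces the ring carbonyl carbon equatorial and the spectator prenyl axial, so that a given alkene face can be used by only one of the two prenyl groups and the face selection of the catalyst is relayed into closure of the pro-R prenyl group and hence the (R) quaternary centre, after which 8 has β-hydrogens only on C4 and loses palladium hydride to give the cis ring alkene while benzoquinone returns zerovalent palladium to the divalent state; the closest known reaction type is the Pd(OCOCF3)2/SPRIX/benzoquinone 6-endo Wacker-type cyclisation of 2-prenyl- and 2-geranylphenols to 2H-chromenes, which has not been shown for enol (vinylogous acid) nucleophiles, for prenyl groups on a quaternary sp3 carbon, or as a desymmetrisation.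

## Compound list

1 | phloroglucinol (benzene-1,3,5-triol) | Oc1cc(O)cc(O)c1 | starting material
2 | isovaleryl chloride (3-methylbutanoyl chloride) | CC(C)CC(=O)Cl | starting material
3 | phlorisovalerophenone, 3-methyl-1-(2,4,6-trihydroxyphenyl)butan-1-one | CC(C)CC(=O)c1c(O)cc(O)cc1O | intermediate
4 | prenyl bromide (1-bromo-3-methylbut-2-ene) | CC(C)=CCBr | starting material
5 | monoprenylphlorisovalerophenone, 3-methyl-1-[2,4,6-trihydroxy-3-(3-methylbut-2-en-1-yl)phenyl]butan-1-one | CC(C)CC(=O)c1c(O)cc(O)c(CC=C(C)C)c1O | intermediate
6 | deoxyhumulone, 3-methyl-1-[2,4,6-trihydroxy-3,5-bis(3-methylbut-2-en-1-yl)phenyl]butan-1-one | CC(C)CC(=O)c1c(O)c(CC=C(C)C)c(O)c(CC=C(C)C)c1O | intermediate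
7 | lupulone, 3,5-dihydroxy-2-(3-methylbutanoyl)-4,6,6-tris(3-methylbut-2-en-1-yl)cyclohexa-2,4-dien-1-one (achiral) | CC(C)CC(=O)C1=C(O)C(CC=C(C)C)=C(O)C(CC=C(C)C)(CC=C(C)C)C1=O | intermediate
8 | [(3S,4aR)-7-hydroxy-2,2-dimethyl-6-(3-methylbutanoyl)-5-oxo-4a,8-bis(3-methylbut-2-en-1-yl)-3,4,4a,5-tetrahydro-2H-chromen-3-yl]palladium trifluoroacetate, palladium trans to the angular prenyl group (SPRIX ligand on palladium not drawn; C3 is erased in the elimination) | CC(C)=CCC1=C2OC(C)(C)[C@@H]([Pd]OC(=O)C(F)(F)F)C[C@@]2(CC=C(C)C)C(=O)C(C(=O)CC(C)C)=C1O | intermediate
9 | (4aR)-7-hydroxy-2,2-dimethyl-6-(3-methylbutanoyl)-4a,8-bis(3-methylbut-2-en-1-yl)-2H-chromen-5(4aH)-one | CC(C)=CCC1=C2OC(C)(C)C=C[C@@]2(CC=C(C)C)C(=O)C(C(=O)CC(C)C)=C1O | target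

## Step count and risks

Total step count: 3. Longest linear sequence: 3 (1 → 3 → 7 → 9).

**Risk A, step 3 (the proposed new step).**

What can go wrong:
- The prenyl group on the sp2 carbon C4 can close on the same oxygen O5 to give a chromene-type isomer. Any oxidant that abstracts C–H would prefer that group, which is why an alkene-activating catalyst is used.
- A C6 prenyl group can close on O1 instead of O5.
- The β-triketone can bind divalent palladium as an O,O-chelate and slow turnover.
- The enantiomeric excess is unknown.
- A second cyclisation can follow, which is why benzoquinone and conversion are limited.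

What favours the wanted closure:
- Two C6 prenyl groups compete against one C4 prenyl group.
- C6 benefits from the gem-dialkyl effect.
- The C6 closure goes through an unstrained chair. The C4 closure needs a half-chair that pushes the side chain into the ring plane against O3 and O5.
- O5 is the only enol oxygen outside the hydrogen-bonded triketone.
- The isomers can be told apart by HMBC, from the olefinic H4 to the sp3 quaternary carbon C4a.

Fallback (known chemistry), from 7 back to 9:
- N-(phenylselanyl)phthalimide and catalytic camphorsulfonic acid in CH2Cl2 at −78 °C give, by 6-endo selenoetherification, the racemic trans phenylselanyl dihydropyran F1.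
- F1 is a stable compound and is separated on silica from isomers closed through the C4 prenyl group.
- H2O2/pyridine in CH2Cl2 at 0 °C gives the selenoxide F2.
- On warming to 25 °C, F2 undergoes syn elimination toward its only β-hydrogens to give the racemic target F3.
- Preparative supercritical-fluid chromatography on an amylose-based chiral phase then delivers 9. The configuration is assigned by electronic circular dichroism against calculation.

**Risk B, step 2.**

The one-pot triple alkylation can give mixtures of di-, tri- and tetraprenyl compounds and some O-prenyl ethers. Compound 7 also autoxidises in air.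

Fallback, from 3 back to 7:
- 3 is prenylated only twice (4, 2.0 equiv, aq KOH, 0 °C) and deoxyhumulone 6 is isolated by chromatography.
- The third, dearomatising prenyl group is then installed by a different mechanism, a Tsuji–Trost allylic alkylation. The conditions are commercial prenyl acetate, Pd(PPh3)4 (5 mol %) and Et3N in THF at 25 °C.
- The soft π-prenyl complex of divalent palladium is attacked at its CH2 terminus by the prenylated ring carbon. The amount of electrophile is set by stoichiometry.
- No compound outside the list is made (F0).

**Risk C, step 1.**

Poor solubility of 1, diacylation, and emulsions from the aluminium salts can lower the yield.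

Fallback, from 1 back to 3:
- A Houben–Hoesch reaction with isovaleronitrile, ZnCl2 and dry HCl in Et2O at 0 °C precipitates the ketimine hydrochloride F4. This salt cannot react a second time.
- F4 is filtered off and hydrolysed in boiling water to 3.

## Further compounds

F1 | step 3 | racemic trans-7-hydroxy-2,2-dimethyl-6-(3-methylbutanoyl)-4a,8-bis(3-methylbut-2-en-1-yl)-3-(phenylselanyl)-3,4-dihydro-2H-chromen-5(4aH)-one | CC(C)=CCC1=C2OC(C)(C)C([Se]c3ccccc3)CC2(CC=C(C)C)C(=O)C(C(=O)CC(C)C)=C1O
F2 | step 3 | selenoxide of F1 (racemic, mixture at selenium) | CC(C)=CCC1=C2OC(C)(C)C([Se](=O)c3ccccc3)CC2(CC=C(C)C)C(=O)C(C(=O)CC(C)C)=C1O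
F3 | step 3 | racemic 7-hydroxy-2,2-dimethyl-6-(3-methylbutanoyl)-4a,8-bis(3-methylbut-2-en-1-yl)-2H-chromen-5(4aH)-one | CC(C)=CCC1=C2OC(C)(C)C=CC2(CC=C(C)C)C(=O)C(C(=O)CC(C)C)=C1O
F0 | step 2 | none | none
F4 | step 1 | 3-methyl-1-(2,4,6-trihydroxyphenyl)butan-1-iminium chloride | CC(C)CC(=[NH2+])c1c(O)cc(O)cc1O.[Cl-]
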